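**Retrosynthetic overview** (ring numbering: C1 = C=O, C2=C3(CH3), C4 = CHOH, C5 = CH–side chain, C6 = CH2; the target is (4S,5S), hydroxyl and side chain cis)
1. The only ring is closed last: C2=C3 by ring-closing metathesis of an acyclic γ-hydroxy vinyl ketone that already carries both stereocentres.
2. That ketone comes from vinylmagnesium bromide and a trans-γ-lactone; the lactone comes from a γ-hydroxy Z-enol carbamate by unmasking and oxidation.
3. Key bond C4–C5: methacrolein plus a chiral homoenolate equivalent (α-titanated E-allyl carbamate, (−)-sparteine) in a Hoppe homoaldol reaction; C5 is the β-carbon of the later C1 carbonyl, and C4 and C5 are set together.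
4. The allyl carbamate comes from geranylgeranyl bromide and propargyl carbamate by hydrozirconation and palladium-catalysed alkenyl–allyl coupling.

Assumption: all-E geranylgeranyl bromide and (−)-sparteine are bought as catalogue reagents.

**Step 1**
Reactants: 1 prop-2-yn-1-ol; 2 N,N-diisopropylcarbamoyl chloride
Product: 3 prop-2-yn-1-yl N,N-diisopropylcarbamate
Conditions: pyridine, 90 °C
Reagents that add atoms: none
Why: O-carbamoylation (acyl substitution at the carbamoyl chloride by the alcohol, pyridine as base); no stereocentre.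

**Step 2**
Reactants: 3 prop-2-yn-1-yl N,N-diisopropylcarbamate; 4 (2E,6E,10E)-geranylgeranyl bromide
Product: 6 (2E,5E,9E,13E)-6,10,14,18-tetramethylnonadeca-2,5,9,13,17-pentaen-1-yl N,N-diisopropylcarbamate, via (E)-alkenylzirconocene chloride 5 (not isolated)
Conditions: Cp2Zr(H)Cl (1.1 equiv), THF, rt, 20 min; then 4, Pd(PPh3)4 (5 mol %), THF, rt
Reagents that add atoms: none
Why: Syn hydrozirconation of the terminal alkyne then Negishi-type palladium-catalysed alkenyl–allyl cross-coupling, which joins the E-alkenyl metal to the unsubstituted terminus of the allyl unit with retention of all alkene geometries; no stereocentre.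

**Step 3**
Reactants: 6 the E-allyl carbamate; 7 methacrolein
Product: 10 (1Z,3S,4S)-4-hydroxy-5-methyl-3-[(2E,6E,10E)-3,7,11,15-tetramethylhexadeca-2,6,10,14-tetraen-1-yl]hexa-1,5-dien-1-yl N,N-diisopropylcarbamate, via (S)-allyllithium sparteine complex 8 (not isolated), via (R)-allyltitanium triisopropoxide 9 (not isolated)
Conditions: n-BuLi, (−)-sparteine, toluene, −78 °C, 3 h; Ti(OiPr)4 (4 equiv), −78 °C; then 7, −78 → −40 °C; aq. HCl work-up
Reagents that add atoms: none
Why: Hoppe asymmetric homoaldol reaction, in which carbamate-directed α-lithiation gives the (−)-sparteine-bound (S)-allyllithium 8, titanation with inversion gives (R)-9, and this homoenolate equivalent adds through its γ-carbon to the aldehyde in a chair Zimmerman–Traxler transition state on the titanium-bearing face (carbamate axial, hence Z-enol carbamate; E-allyl unit, hence anti), so C5 (S) follows from the titanium configuration and C4 (S) from the chair.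

**Step 4**
Reactants: 10 the homoaldol adduct
Product: 12 (4S,5S)-5-(prop-1-en-2-yl)-4-[(2E,6E,10E)-3,7,11,15-tetramethylhexadeca-2,6,10,14-tetraen-1-yl]dihydrofuran-2(3H)-one (trans), via lactol 11 (not isolated)
Conditions: MeSO3H (1.2 equiv), THF–H2O (9:1), 40 °C; extract; then TEMPO (20 mol %), PhI(OAc)2 (1.5 equiv), CH2Cl2, rt
Reagents that add atoms: water, O
Why: Acid hydrolysis of the enol carbamate with participation of the γ-hydroxyl (C-protonation, 5-exo trapping, loss of the carbamic acid) gives the lactol, and oxoammonium oxidation (TEMPO/PhI(OAc)2) of the lactol gives the lactone without touching the alkenes or the two non-enolisable stereocentres.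

**Step 5**
Reactants: 12 the trans-lactone; 13 vinylmagnesium bromide
Product: 15 (5S,6S)-6-hydroxy-7-methyl-5-[(2E,6E,10E)-3,7,11,15-tetramethylhexadeca-2,6,10,14-tetraen-1-yl]octa-1,7-dien-3-one, via magnesium hemiketalate 14 (not isolated)
Conditions: 13 (1.1 equiv), THF, −78 °C, 1 h; cold aqueous pH 7 quench
Reagents that add atoms: none
Why: Mono-addition of a Grignard reagent to a γ-lactone, where the tetrahedral magnesium hemiketalate persists at −78 °C and releases the vinyl ketone only on quench, so no second addition occurs and the stereocentres are untouched.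

**Step 6**
Reactants: 15 the γ-hydroxy vinyl ketone
Product: 16 (4S,5S)-4-hydroxy-3-methyl-5-[(2E,6E,10E)-3,7,11,15-tetramethylhexadeca-2,6,10,14-tetraen-1-yl]cyclohex-2-en-1-one (CNP0277821.1)
Conditions: second-generation Grubbs catalyst RuCl2(=CHPh)(PCy3)(H2IMes) (5 mol %), CH2Cl2 (5 mM), 40 °C
Reagents that add atoms: none
Why: Ring-closing metathesis between the vinyl ketone and the hydroxyl-activated 1,1-disubstituted alkene forms C2=C3 of the six-membered ring with loss of ethene, the trisubstituted chain alkenes being slower partners and the stereocentres from step 3 not being involved.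

**Compound list**
1 | prop-2-yn-1-ol | C#CCO | starting material
2 | N,N-diisopropylcarbamoyl chloride | CC(C)N(C(C)C)C(Cl)=O | starting material
3 | prop-2-yn-1-yl N,N-diisopropylcarbamate | C#CCOC(=O)N(C(C)C)C(C)C | intermediate
4 | (2E,6E,10E)-geranylgeranyl bromide | CC(C)=CCC/C(C)=C/CC/C(C)=C/CC/C(C)=C/CBr | starting material
5 | chlorobis(cyclopentadienyl)[(1E)-3-(N,N-diisopropylcarbamoyloxy)prop-1-en-1-yl]zirconium (cyclopentadienyl rings drawn σ-bound) | CC(C)N(C(C)C)C(=O)OC/C=C/[Zr](Cl)(C1C=CC=C1)C1C=CC=C1 | intermediate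
6 | (2E,5E,9E,13E)-6,10,14,18-tetramethylnonadeca-2,5,9,13,17-pentaen-1-yl N,N-diisopropylcarbamate | CC(C)N(C(C)C)C(=O)OC/C=C/C/C=C(\C)CC/C=C(\C)CC/C=C(\C)CCC=C(C)C | intermediate
7 | methacrolein (2-methylprop-2-enal) | CC(=C)C=O | starting material
8 | (S)-1-lithio derivative of 6 as its (−)-sparteine complex (ligand not drawn) | [Li][C@H](OC(=O)N(C(C)C)C(C)C)/C=C/C/C=C(\C)CC/C=C(\C)CC/C=C(\C)CCC=C(C)C | intermediate
9 | (R)-1-(triisopropoxytitanio) derivative of 6 | CC(C)O[Ti](OC(C)C)(OC(C)C)[C@@H](OC(=O)N(C(C)C)C(C)C)/C=C/C/C=C(\C)CC/C=C(\C)CC/C=C(\C)CCC=C(C)C | intermediate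
10 | (1Z,3S,4S)-4-hydroxy-5-methyl-3-[(2E,6E,10E)-3,7,11,15-tetramethylhexadeca-2,6,10,14-tetraen-1-yl]hexa-1,5-dien-1-yl N,N-diisopropylcarbamate (anti) | CC(C)N(C(C)C)C(=O)O/C=C\[C@H](C/C=C(\C)CC/C=C(\C)CC/C=C(\C)CCC=C(C)C)[C@H](O)C(C)=C | intermediate
11 | (4S,5S)-5-(prop-1-en-2-yl)-4-[(2E,6E,10E)-3,7,11,15-tetramethylhexadeca-2,6,10,14-tetraen-1-yl]tetrahydrofuran-2-ol (both anomers) | OC1C[C@H](C/C=C(\C)CC/C=C(\C)CC/C=C(\C)CCC=C(C)C)[C@@H](C(C)=C)O1 | intermediate
12 | (4S,5S)-5-(prop-1-en-2-yl)-4-[(2E,6E,10E)-3,7,11,15-tetramethylhexadeca-2,6,10,14-tetraen-1-yl]dihydrofuran-2(3H)-one (trans) | O=C1C[C@H](C/C=C(\C)CC/C=C(\C)CC/C=C(\C)CCC=C(C)C)[C@@H](C(C)=C)O1 | intermediate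
13 | vinylmagnesium bromide | C=C[Mg]Br | starting material
14 | bromomagnesium (4S,5S)-2-ethenyl-5-(prop-1-en-2-yl)-4-[(2E,6E,10E)-3,7,11,15-tetramethylhexadeca-2,6,10,14-tetraen-1-yl]tetrahydrofuran-2-olate | C=CC1(O[Mg]Br)C[C@H](C/C=C(\C)CC/C=C(\C)CC/C=C(\C)CCC=C(C)C)[C@@H](C(C)=C)O1 | intermediate
15 | (5S,6S)-6-hydroxy-7-methyl-5-[(2E,6E,10E)-3,7,11,15-tetramethylhexadeca-2,6,10,14-tetraen-1-yl]octa-1,7-dien-3-one | C=CC(=O)C[C@H](C/C=C(\C)CC/C=C(\C)CC/C=C(\C)CCC=C(C)C)[C@H](O)C(C)=C | intermediate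
16 | (4S,5S)-4-hydroxy-3-methyl-5-[(2E,6E,10E)-3,7,11,15-tetramethylhexadeca-2,6,10,14-tetraen-1-yl]cyclohex-2-en-1-one | CC(C)=CCC/C(C)=C/CC/C(C)=C/CC/C(C)=C/C[C@H]1CC(=O)C=C(C)[C@H]1O | target

**Totals**
Total step count: 6. Longest linear sequence: 6 (1 → 3 → 6 → 10 → 12 → 15 → 16); 4, 7 and 13 enter as purchased reagents.

**Three steps most likely to fail**

First, the homoaldol of step 3. The γ-regioselectivity and the Z/anti outcome are secure. The enantiomeric excess is not: the crotyl precedent relies on crystallisation of the lithium–sparteine complex, which this lipophilic C23 carbamate may not show, and the sense of induction is assigned by analogy.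

Second, the metathesis of step 6. The ruthenium carbene on the vinyl ketone can also close a six-membered ring onto the first chain alkene (cutting off the C17 tail), and closure onto a 1,1-disubstituted alkene next to an enone can be sluggish. The fallback avoids metathesis, sets out from 10 and comes back at 16. The C4 hydroxyl is silylated (i-Pr3SiOTf, 2,6-lutidine) to (1Z,3S,4S)-5-methyl-3-[(2E,6E,10E)-3,7,11,15-tetramethylhexadeca-2,6,10,14-tetraen-1-yl]-4-(triisopropylsilyloxy)hexa-1,5-dien-1-yl N,N-diisopropylcarbamate F1. Hydrolysis of the enol carbamate (MeSO3H, wet THF, 40 °C), now without a neighbouring hydroxyl, gives the open aldehyde (3S,4S)-5-methyl-3-[(2E,6E,10E)-3,7,11,15-tetramethylhexadeca-2,6,10,14-tetraen-1-yl]-4-(triisopropylsilyloxy)hex-5-enal F2. Me2AlCl (CH2Cl2, −78 °C) triggers a Snider carbonyl-ene cyclisation: the aldehyde carbon bonds to the methylene terminus of the isopropenyl group and a methyl hydrogen is transferred, giving (4S,5S)-3-methylidene-5-[(2E,6E,10E)-3,7,11,15-tetramethylhexadeca-2,6,10,14-tetraen-1-yl]-4-(triisopropylsilyloxy)cyclohexan-1-ol F3 as a C1 epimer mixture. Dess–Martin oxidation gives the β,γ-unsaturated ketone (4S,5S)-3-methylidene-5-[(2E,6E,10E)-3,7,11,15-tetramethylhexadeca-2,6,10,14-tetraen-1-yl]-4-(triisopropylsilyloxy)cyclohexan-1-one F4. Catalytic DBU moves the double bond into conjugation, giving (4S,5S)-3-methyl-5-[(2E,6E,10E)-3,7,11,15-tetramethylhexadeca-2,6,10,14-tetraen-1-yl]-4-(triisopropylsilyloxy)cyclohex-2-en-1-one F5. Bu4NF buffered with AcOH removes the silyl group to give 16.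

Third, the vinyl addition of step 5. Double addition, or conjugate addition to the vinyl ketone if the hemiketalate collapses early, would erode the yield of the sensitive product 15. The fallback sets out from 12 and comes back at 15 through an isolated acyl-transfer intermediate. The lactone is opened with MeNH(OMe)·HCl/Me3Al (CH2Cl2, 0 °C → rt) to (3S,4S)-4-hydroxy-N-methoxy-N,5-dimethyl-3-[(2E,6E,10E)-3,7,11,15-tetramethylhexadeca-2,6,10,14-tetraen-1-yl]hex-5-enamide F6. This is used at once (it relactonises on standing) with excess 13 in THF at −78 → 0 °C; the first equivalent forms the magnesium alkoxide and the chelated adduct cannot over-add. Inverse quench into cold aqueous KHSO4 gives 15.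

**Further compounds**
F1 | step 6 | (1Z,3S,4S)-5-methyl-3-[(2E,6E,10E)-3,7,11,15-tetramethylhexadeca-2,6,10,14-tetraen-1-yl]-4-(triisopropylsilyloxy)hexa-1,5-dien-1-yl N,N-diisopropylcarbamate | CC(C)N(C(C)C)C(=O)O/C=C\[C@H](C/C=C(\C)CC/C=C(\C)CC/C=C(\C)CCC=C(C)C)[C@H](O[Si](C(C)C)(C(C)C)C(C)C)C(C)=C
F2 | step 6 | (3S,4S)-5-methyl-3-[(2E,6E,10E)-3,7,11,15-tetramethylhexadeca-2,6,10,14-tetraen-1-yl]-4-(triisopropylsilyloxy)hex-5-enal | O=CC[C@H](C/C=C(\C)CC/C=C(\C)CC/C=C(\C)CCC=C(C)C)[C@H](O[Si](C(C)C)(C(C)C)C(C)C)C(C)=C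
F3 | step 6 | (4S,5S)-3-methylidene-5-[(2E,6E,10E)-3,7,11,15-tetramethylhexadeca-2,6,10,14-tetraen-1-yl]-4-(triisopropylsilyloxy)cyclohexan-1-ol (C1 epimers) | OC1C[C@H](C/C=C(\C)CC/C=C(\C)CC/C=C(\C)CCC=C(C)C)[C@H](O[Si](C(C)C)(C(C)C)C(C)C)C(=C)C1
F4 | step 6 | (4S,5S)-3-methylidene-5-[(2E,6E,10E)-3,7,11,15-tetramethylhexadeca-2,6,10,14-tetraen-1-yl]-4-(triisopropylsilyloxy)cyclohexan-1-one | O=C1C[C@H](C/C=C(\C)CC/C=C(\C)CC/C=C(\C)CCC=C(C)C)[C@H](O[Si](C(C)C)(C(C)C)C(C)C)C(=C)C1
F5 | step 6 | (4S,5S)-3-methyl-5-[(2E,6E,10E)-3,7,11,15-tetramethylhexadeca-2,6,10,14-tetraen-1-yl]-4-(triisopropylsilyloxy)cyclohex-2-en-1-one | CC(C)=CCC/C(C)=C/CC/C(C)=C/CC/C(C)=C/C[C@H]1CC(=O)C=C(C)[C@H]1O[Si](C(C)C)(C(C)C)C(C)C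
F6 | step 5 | (3S,4S)-4-hydroxy-N-methoxy-N,5-dimethyl-3-[(2E,6E,10E)-3,7,11,15-tetramethylhexadeca-2,6,10,14-tetraen-1-yl]hex-5-enamide | CON(C)C(=O)C[C@H](C/C=C(\C)CC/C=C(\C)CC/C=C(\C)CCC=C(C)C)[C@H](O)C(C)=C
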